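**Retrosynthetic overview**
1. The target is two 7,8,4'-trihydroxyflavan-3,4-diol units joined C4–O–C4 (flavan numbering: ring C = O1, C2, C3, C4; ring A = C4a to C8a; ring B on C2). Unit A is all-cis (2R,3R,4R); unit B is 2,3-trans-3,4-cis (2S,3R,4R).
2. The strategy rests on C4 of unit B: it carries the ether oxygen and sits between C3 and C4a of ring A. It is therefore taken back to the carboxyl carbon of a ring A benzoate whose ester oxygen is O-4 of unit A. The C3–C4 bond is then made by ester methylenation and ring-closing metathesis onto a vinyl group on C2, which closes ring C of unit B last, as a 4-alkoxyflav-3-ene.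
3. O-3 and H-4 of unit B follow from that enol ether: epoxidation anti to the C2 aryl, then hydride to C4 anti to O-3. Silyl, mesyl and benzyl groups are removed in that order.
4. Acid half: a 2-hydroxybenzoate and 4-benzyloxycinnamyl carbonate, joined by iridium-catalysed branched allylic etherification, which sets C2 of unit B.
5. Unit A alcohol: ring C is formed first as a chromone; C2 by asymmetric conjugate arylation; O-3 cis to the aryl by bromohydrin, cis-epoxide and oxidative opening; C4 by hydride reduction. Ring A of unit A stays a bis-mesylate so that its C4–O bond cannot ionise.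

Key step: step 16

Assumption: the ligand enantiomers named in steps 3 and 13 are assigned by analogy with the usual sense of induction of these catalyst families; should 6 or 20 form as the antipode, the other ligand enantiomer is used and nothing else changes.

**Step 1**
Reactants: 1 2',3',4'-trihydroxyacetophenone
Product: 2 4-acetyl-3-hydroxy-1,2-phenylene dimethanesulfonate
Conditions: MsCl (2.05 equiv), Et3N, CH2Cl2, −20 → 0 °C
Reagents that add atoms: methanesulfonyl chloride CS(=O)(=O)Cl
Why: O-sulfonylation of phenols; the 2'-hydroxyl is held in a hydrogen bond to the acetyl carbonyl and is the least nucleophilic, so two equivalents of MsCl should take O-4' and O-3', and the mesylates make ring A of unit A electron-poor for the rest of the route.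

**Step 2**
Reactants: 2 4-acetyl-3-hydroxy-1,2-phenylene dimethanesulfonate
Product: 4 4-oxo-4H-chromene-7,8-diyl dimethanesulfonate, via enaminone 3 (not isolated)
Conditions: Me2NCH(OMe)2, toluene, 80 °C; then conc. HCl, CH2Cl2, 40 °C
Reagents that add atoms: N,N-dimethylformamide dimethyl acetal COC(OC)N(C)C (its CH carbon becomes C2 of the chromone; NMe2 is carried in 3 only)
Why: enaminone route to chromones: condensation at the acetyl methyl group, then acid-promoted oxa-Michael addition of the phenol and loss of dimethylamine closes ring C of unit A.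

**Step 3**
Reactants: 4 4-oxo-4H-chromene-7,8-diyl dimethanesulfonate; 5 4-(benzyloxy)phenylboronic acid
Product: 6 (2S)-2-[4-(benzyloxy)phenyl]-4-oxochroman-7,8-diyl dimethanesulfonate
Conditions: Pd(OCOCF3)2 (5 mol%), (R)-4-tert-butyl-2-(pyridin-2-yl)-4,5-dihydrooxazole (6 mol%), NH4PF6 (30 mol%), H2O (5 equiv), ClCH2CH2Cl, 60 °C
Reagents that add atoms: none
Why: palladium-catalysed asymmetric conjugate addition of an arylboronic acid (arylpalladium insertion into C2=C3, then protonolysis of the palladium enolate); the pyridine-oxazoline ligand selects the enone face and sets C2 (S in the flavanone, the spatial arrangement of C2 in unit A), and the electron-poor chromone is a good acceptor.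

**Step 4**
Reactants: 6 (2S)-2-[4-(benzyloxy)phenyl]-4-oxochroman-7,8-diyl dimethanesulfonate
Product: 7 (2S,4S)-2-[4-(benzyloxy)phenyl]-4-hydroxychroman-7,8-diyl dimethanesulfonate (2,4-cis)
Conditions: NaBH4, MeOH–THF, 0 °C
Reagents that add atoms: none
Why: borohydride reduction of the aryl ketone with axial hydride delivery should give the 2,4-cis alcohol; the configuration at C4 does not matter because this centre is removed in step 5.

**Step 5**
Reactants: 7 (2S,4S)-2-[4-(benzyloxy)phenyl]-4-hydroxychroman-7,8-diyl dimethanesulfonate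
Product: 8 (2S)-2-[4-(benzyloxy)phenyl]-2H-chromene-7,8-diyl dimethanesulfonate
Conditions: Burgess reagent (MeO2CN−SO2N+Et3), toluene, 60 °C, dark
Reagents that add atoms: none
Why: Burgess dehydration (syn elimination through the sulfamate ester) gives the C3=C4 alkene under neutral conditions, which spares the ionisable C2–O1 bond and the stereocentre at C2.

**Step 6**
Reactants: 8 (2S)-2-[4-(benzyloxy)phenyl]-2H-chromene-7,8-diyl dimethanesulfonate
Product: 10 (2R,3R,4R)-2-[4-(benzyloxy)phenyl]-3,4-epoxychroman-7,8-diyl dimethanesulfonate (oxirane cis to the aryl), via bromohydrin 9 (not isolated)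
Conditions: NBS, THF–H2O (4:1), 0 °C; then Cs2CO3, MeCN, rt
Reagents that add atoms: water O (oxygen of 9 and 10); N-bromosuccinimide O=C1CCC(=O)N1Br (bromine carried in 9 only)
Why: halohydrin formation followed by intramolecular Williamson closure: the bromonium ion forms on the face away from the C2 aryl and water opens it at benzylic C4 (anti addition), then the C4 alkoxide displaces bromide at C3 with inversion, which places both C–O bonds on the aryl face and so sets C3 and C4 as the epoxide that direct epoxidation does not give.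

**Step 7**
Reactants: 10 (2R,3R,4R)-2-[4-(benzyloxy)phenyl]-3,4-epoxychroman-7,8-diyl dimethanesulfonate
Product: 12 (2R,3S)-2-[4-(benzyloxy)phenyl]-3-[(tert-butyldimethylsilyl)oxy]-4-oxochroman-7,8-diyl dimethanesulfonate (2,3-cis), via alkoxysulfonium triflate 11 (not isolated)
Conditions: DMSO (10 equiv), TBSOTf (1.2 equiv), CH2Cl2, −78 → −30 °C; then Et3N (5 equiv), −78 → 0 °C
Reagents that add atoms: dimethyl sulfoxide CS(C)=O (ketone oxygen); tert-butyldimethylsilyl trifluoromethanesulfonate CC(C)(C)[Si](C)(C)OS(=O)(=O)C(F)(F)F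
Why: oxidative opening of an epoxide by DMSO (alkoxysulfonium route with Swern-type collapse): the silyl triflate activates and caps the epoxide oxygen on C3, DMSO opens at benzylic C4, and the amine converts the alkoxysulfonium to the C4 ketone, so the C3–O bond is never broken and the 2,3-cis relation is carried into a silyl ether.

**Step 8**
Reactants: 12 (2R,3S)-2-[4-(benzyloxy)phenyl]-3-[(tert-butyldimethylsilyl)oxy]-4-oxochroman-7,8-diyl dimethanesulfonate
Product: 13 (2R,3R,4R)-2-[4-(benzyloxy)phenyl]-3-[(tert-butyldimethylsilyl)oxy]-4-hydroxychroman-7,8-diyl dimethanesulfonate (all-cis)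
Conditions: NaBH4, CeCl3·7H2O, MeOH–THF, −40 °C
Reagents that add atoms: none
Why: diastereoselective borohydride reduction (Luche conditions): hydride arrives along the axial trajectory, anti to the pseudo-axial 3-silyloxy group and on the face away from both substituents, which places the new hydroxyl cis to O-3 and to the aryl (C4 R), as expected for 2,3-cis 3-oxygenated flavanones.

**Step 9**
Reactants: 14 4-hydroxycinnamic acid
Product: 15 benzyl (E)-3-[4-(benzyloxy)phenyl]prop-2-enoate
Conditions: BnBr (2.3 equiv), K2CO3, DMF, 60 °C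
Reagents that add atoms: benzyl bromide BrCc1ccccc1
Why: Williamson O-benzylation of the phenoxide and the carboxylate in one operation.

**Step 10**
Reactants: 15 benzyl (E)-3-[4-(benzyloxy)phenyl]prop-2-enoate
Product: 16 (E)-3-[4-(benzyloxy)phenyl]prop-2-en-1-ol
Conditions: i-Bu2AlH (2.5 equiv), CH2Cl2, −78 → 0 °C; KNaC4H4O6 (aq) work-up
Reagents that add atoms: none
Why: 1,2-reduction of the α,β-unsaturated ester by the aluminium hydride gives the (E)-allylic alcohol and leaves the alkene and the benzyl ether alone.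

**Step 11**
Reactants: 16 (E)-3-[4-(benzyloxy)phenyl]prop-2-en-1-ol
Product: 17 (E)-3-[4-(benzyloxy)phenyl]prop-2-en-1-yl methyl carbonate
Conditions: ClCO2Me, pyridine, CH2Cl2, 0 °C
Reagents that add atoms: methyl chloroformate COC(=O)Cl
Why: O-acylation with a chloroformate gives the linear allylic carbonate that serves as the allyl-iridium precursor.

**Step 12**
Reactants: 18 2,3,4-trihydroxybenzoic acid
Product: 19 benzyl 3,4-bis(benzyloxy)-2-hydroxybenzoate
Conditions: BnBr (3.1 equiv), K2CO3, DMF, rt
Reagents that add atoms: benzyl bromide BrCc1ccccc1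
Why: Williamson benzylation of the carboxylate and of O-3 and O-4; the 2-hydroxyl is hydrogen-bonded to the ester carbonyl and should stay free as the nucleophile for step 13.

**Step 13**
Reactants: 19 benzyl 3,4-bis(benzyloxy)-2-hydroxybenzoate; 17 (E)-3-[4-(benzyloxy)phenyl]prop-2-en-1-yl methyl carbonate
Product: 20 benzyl 3,4-bis(benzyloxy)-2-{[(1R)-1-[4-(benzyloxy)phenyl]prop-2-en-1-yl]oxy}benzoate
Conditions: [Ir(cod)Cl]2 (2 mol%), (Ra,Rc,Rc)-O,O'-(1,1'-binaphthyl-2,2'-diyl) N,N-bis(1-phenylethyl)phosphoramidite (4 mol%), n-PrNH2 activation, K3PO4 (20 mol%), THF, 35 °C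
Reagents that add atoms: none
Why: iridium-catalysed enantioselective allylic etherification: the carbonate ionises to an allyliridium complex and the phenoxide attacks the aryl-substituted terminus (branched selectivity) on the face chosen by the cyclometalated phosphoramidite, which sets the (R) centre that becomes C2 of unit B, while methoxide from the leaving group regenerates the phenoxide.

**Step 14**
Reactants: 20 benzyl 3,4-bis(benzyloxy)-2-{[(1R)-1-[4-(benzyloxy)phenyl]prop-2-en-1-yl]oxy}benzoate
Product: 21 3,4-bis(benzyloxy)-2-{[(1R)-1-[4-(benzyloxy)phenyl]prop-2-en-1-yl]oxy}benzoic acid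
Conditions: LiOH, THF–MeOH–H2O, 40 °C; then 0.5 M HCl to pH 4, 0 °C
Reagents that add atoms: lithium hydroxide [Li+].[OH-]
Why: saponification of the benzyl ester; base does not touch the allylic aryl ether or its stereocentre, and the acid is set free cold at pH 4 so that the p-alkoxybenzylic ether does not ionise.

**Step 15**
Reactants: 21 3,4-bis(benzyloxy)-2-{[(1R)-1-[4-(benzyloxy)phenyl]prop-2-en-1-yl]oxy}benzoic acid; 13 (2R,3R,4R)-2-[4-(benzyloxy)phenyl]-3-[(tert-butyldimethylsilyl)oxy]-4-hydroxychroman-7,8-diyl dimethanesulfonate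
Product: 23 ester of the C4 hydroxyl of 13 (all-cis unit A unchanged) with acid 21 ((R)-allylic ether unchanged), via mixed anhydride 22 (not isolated)
Conditions: 2,4,6-Cl3C6H2COCl, Et3N, THF, rt; then 13, DMAP, toluene, rt → 40 °C
Reagents that add atoms: 2,4,6-trichlorobenzoyl chloride O=C(Cl)c1c(Cl)cc(Cl)cc1Cl (acyl group carried in 22 only)
Why: Yamaguchi esterification: DMAP attacks the mixed anhydride at the less hindered carbonyl and the acylpyridinium acylates the equatorial C4 hydroxyl of 13, with the C4–O bond and all stereocentres retained.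

**Step 16**
Reactants: 23 ester of the C4 hydroxyl of 13 with acid 21
Product: 25 protected unit A (as in 13) carrying on O-4 the (2R)-7,8-bis(benzyloxy)-2-[4-(benzyloxy)phenyl]-2H-chromen-4-yl group, via acyclic enol ether 24 (not isolated)
Conditions: Cp2Ti(μ-CH2)(μ-Cl)AlMe2 (Tebbe reagent, 2 equiv), pyridine (cat.), THF–toluene, −40 °C → rt; NaOH (aq), filtration through basic Al2O3; then second-generation Grubbs catalyst (H2IMes)(PCy3)Cl2Ru=CHPh (10 mol%), toluene, 50 °C, dark
Reagents that add atoms: Tebbe reagent C[Al-]1(C)C[Ti](C2C=CC=C2)(C2C=CC=C2)[Cl+]1 (its CH2 is carried in 24 only and leaves as ethene)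
Why: The titanium methylidene released from the Tebbe reagent adds to the ester carbonyl and the oxatitanacyclobutane collapses to Cp2Ti=O and the 1-alkoxy-1-arylethene 24 (carbonyl methylenation), with no Brønsted acid present. The ruthenium carbene then loads at the terminal vinyl group, closes onto the 1,1-disubstituted enol ether through a ruthenacyclobutane and releases ethene, which forms the C3–C4 bond of unit B as the enol ether double bond; the closest known reaction type is the two-stage olefinic ester cyclisation (ester methylenation, then ring-closing enol ether–olefin metathesis) used for cyclic enol ethers. Ring C of unit B is closed as a six-membered ring by ring-closing metathesis between two ortho-disposed arms of ring A, C4 on C4a and the O1–C2 arm on C8a, which gives the 4-alkoxy-2H-chromene. No stereocentre is formed: C2 of unit B comes from step 13 and C2, C3 and C4 of unit A from steps 3 to 8, and none of them lies on a reacting atom. The step needs methylenation of the one ester in the presence of aryl mesylates, benzyl ethers and a silyl ether, and ring closure in preference to cross-metathesis; the ester is the only carbonyl group, and the ortho tether with a six-membered ring makes closure intramolecular. Pyridine and the basic quench keep the aluminium by-products away from the enol ether, and the closure is run in the dark at moderate temperature so that the 2H-chromene does not open electrocyclically and lose C2.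

**Step 17**
Reactants: 25 protected unit A carrying on O-4 the (2R)-7,8-bis(benzyloxy)-2-[4-(benzyloxy)phenyl]-2H-chromen-4-yl group
Product: 27 protected unit A (as in 13) bearing on O-4 the (2S,3R,4R)-7,8-bis(benzyloxy)-2-[4-(benzyloxy)phenyl]-3-hydroxychroman-4-yl group (unit B 2,3-trans-3,4-cis), via epoxy ketal 26 (not isolated)
Conditions: DMDO (acetone), CH2Cl2, −78 °C, volatiles removed cold; then Et3SiH (10 equiv), BF3·OEt2 (1.2 equiv), CH2Cl2, −90 → −78 °C; Et3N then NaHCO3 (aq)
Reagents that add atoms: dimethyldioxirane CC1(C)OO1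
Why: epoxidation of the electron-rich enol ether on the face away from the C2 aryl of unit B sets C3 (O anti to the aryl, 2,3-trans), and Lewis-acid opening of the epoxy ketal at C4 with hydride transfer from the silane on the face opposite the departing oxygen (reductive opening of an enol ether epoxide, invertive as in openings of 1,2-anhydro sugars and trans to O-3 as in captures of flavan-4-yl cations) should set C4 with the ether oxygen cis to the new hydroxyl, while the mesylates on ring A of unit A keep the oxocarbenium ion from shedding unit A as a benzylic cation.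

**Step 18**
Reactants: 27 protected dimer with silyl ether on O-3 of unit A
Product: 28 the same dimer with free 3-hydroxyl on unit A (unit A 2R,3R,4R; unit B 2S,3R,4R)
Conditions: Bu4NF (2 equiv), AcOH (2 equiv), THF, 0 °C → rt
Reagents that add atoms: none
Why: fluoride-mediated desilylation, buffered with acetic acid so that the aryl mesylates and the benzylic ether are not exposed to alkoxide.

**Step 19**
Reactants: 28 dimer with mesylates on O-7 and O-8 of unit A
Product: 29 dimer with free 7,8-catechol on unit A and four benzyl ethers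
Conditions: LiN(i-Pr)2 (8 equiv), THF, −78 → −40 °C; NH4Cl (aq)
Reagents that add atoms: none
Why: cleavage of aryl mesylates by lithium diisopropylamide: deprotonation of the S-methyl group and loss of sulfene (E1cB) releases the two phenoxides at low temperature without acid or nucleophile, which the bis-benzylic ether would not tolerate.

**Step 20**
Reactants: 29 dimer with free 7,8-catechol on unit A and four benzyl ethers
Product: 30 CNP0241481.1
Conditions: H2 (1 atm), Pd(OH)2/C, EtOAc–MeOH, rt
Reagents that add atoms: none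
Why: hydrogenolysis of the four benzyl aryl ethers under neutral conditions should give the target with toluene as the only by-product, since primary benzyl aryl ethers cleave much faster than the secondary dibenzylic C4–O–C4 ether.

**Compound list**
1 | 2',3',4'-trihydroxyacetophenone | CC(=O)c1ccc(O)c(O)c1O | starting material
2 | 4-acetyl-3-hydroxy-1,2-phenylene dimethanesulfonate | CC(=O)c1ccc(OS(C)(=O)=O)c(OS(C)(=O)=O)c1O | intermediate
3 | (E)-3-(dimethylamino)-1-[2-hydroxy-3,4-bis(methanesulfonyloxy)phenyl]prop-2-en-1-one | CN(C)/C=C/C(=O)c1ccc(OS(C)(=O)=O)c(OS(C)(=O)=O)c1O | intermediate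
4 | 4-oxo-4H-chromene-7,8-diyl dimethanesulfonate | O=c1ccoc2c1ccc(OS(C)(=O)=O)c2OS(C)(=O)=O | intermediate
5 | 4-(benzyloxy)phenylboronic acid | OB(O)c1ccc(OCc2ccccc2)cc1 | starting material
6 | (2S)-2-[4-(benzyloxy)phenyl]-4-oxochroman-7,8-diyl dimethanesulfonate | O=C1C[C@@H](c2ccc(OCc3ccccc3)cc2)Oc2c1ccc(OS(C)(=O)=O)c2OS(C)(=O)=O | intermediate
7 | (2S,4S)-2-[4-(benzyloxy)phenyl]-4-hydroxychroman-7,8-diyl dimethanesulfonate | O[C@H]1C[C@@H](c2ccc(OCc3ccccc3)cc2)Oc2c1ccc(OS(C)(=O)=O)c2OS(C)(=O)=O | intermediate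
8 | (2S)-2-[4-(benzyloxy)phenyl]-2H-chromene-7,8-diyl dimethanesulfonate | C1=C[C@@H](c2ccc(OCc3ccccc3)cc2)Oc2c1ccc(OS(C)(=O)=O)c2OS(C)(=O)=O | intermediate
9 | (2R,3S,4R)-2-[4-(benzyloxy)phenyl]-3-bromo-4-hydroxychroman-7,8-diyl dimethanesulfonate (Br trans to aryl, OH trans to Br) | O[C@H]1[C@H](Br)[C@@H](c2ccc(OCc3ccccc3)cc2)Oc2c1ccc(OS(C)(=O)=O)c2OS(C)(=O)=O | intermediate
10 | (2R,3R,4R)-2-[4-(benzyloxy)phenyl]-3,4-epoxychroman-7,8-diyl dimethanesulfonate (oxirane cis to aryl) | C(c1ccccc1)Oc1ccc(cc1)[C@H]2Oc3c(ccc(OS(C)(=O)=O)c3OS(C)(=O)=O)[C@H]4O[C@@H]24 | intermediate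
11 | {[(2R,3S,4S)-2-[4-(benzyloxy)phenyl]-3-[(tert-butyldimethylsilyl)oxy]-7,8-bis(methanesulfonyloxy)chroman-4-yl]oxy}dimethylsulfonium trifluoromethanesulfonate (O-4 trans to O-3) | C(c1ccccc1)Oc1ccc(cc1)[C@H]2Oc3c(ccc(OS(C)(=O)=O)c3OS(C)(=O)=O)[C@H](O[S+](C)C)[C@H]2O[Si](C)(C)C(C)(C)C.[O-]S(=O)(=O)C(F)(F)F | intermediate
12 | (2R,3S)-2-[4-(benzyloxy)phenyl]-3-[(tert-butyldimethylsilyl)oxy]-4-oxochroman-7,8-diyl dimethanesulfonate (2,3-cis) | C(c1ccccc1)Oc1ccc(cc1)[C@H]2Oc3c(ccc(OS(C)(=O)=O)c3OS(C)(=O)=O)C(=O)[C@H]2O[Si](C)(C)C(C)(C)C | intermediate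
13 | (2R,3R,4R)-2-[4-(benzyloxy)phenyl]-3-[(tert-butyldimethylsilyl)oxy]-4-hydroxychroman-7,8-diyl dimethanesulfonate (all-cis) | C(c1ccccc1)Oc1ccc(cc1)[C@H]2Oc3c(ccc(OS(C)(=O)=O)c3OS(C)(=O)=O)[C@@H](O)[C@H]2O[Si](C)(C)C(C)(C)C | intermediate
14 | 4-hydroxycinnamic acid | O=C(O)/C=C/c1ccc(O)cc1 | starting material
15 | benzyl (E)-3-[4-(benzyloxy)phenyl]prop-2-enoate | O=C(OCc1ccccc1)/C=C/c1ccc(OCc2ccccc2)cc1 | intermediate
16 | (E)-3-[4-(benzyloxy)phenyl]prop-2-en-1-ol | OC/C=C/c1ccc(OCc2ccccc2)cc1 | intermediate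
17 | (E)-3-[4-(benzyloxy)phenyl]prop-2-en-1-yl methyl carbonate | COC(=O)OC/C=C/c1ccc(OCc2ccccc2)cc1 | intermediate
18 | 2,3,4-trihydroxybenzoic acid | O=C(O)c1ccc(O)c(O)c1O | starting material
19 | benzyl 3,4-bis(benzyloxy)-2-hydroxybenzoate | O=C(OCc1ccccc1)c1ccc(OCc2ccccc2)c(OCc2ccccc2)c1O | intermediate
20 | benzyl 3,4-bis(benzyloxy)-2-{[(1R)-1-[4-(benzyloxy)phenyl]prop-2-en-1-yl]oxy}benzoate | O=C(OCc1ccccc1)c1ccc(OCc2ccccc2)c(OCc2ccccc2)c1O[C@H](C=C)c1ccc(OCc2ccccc2)cc1 | intermediate
21 | 3,4-bis(benzyloxy)-2-{[(1R)-1-[4-(benzyloxy)phenyl]prop-2-en-1-yl]oxy}benzoic acid | O=C(O)c1ccc(OCc2ccccc2)c(OCc2ccccc2)c1O[C@H](C=C)c1ccc(OCc2ccccc2)cc1 | intermediate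
22 | mixed anhydride of acid 21 with 2,4,6-trichlorobenzoic acid | O=C(OC(=O)c1c(Cl)cc(Cl)cc1Cl)c1ccc(OCc2ccccc2)c(OCc2ccccc2)c1O[C@H](C=C)c1ccc(OCc2ccccc2)cc1 | intermediate
23 | ester of the C4 hydroxyl of 13 (all-cis unit A) with acid 21 ((R)-allylic ether) | C(c1ccccc1)Oc1ccc(cc1)[C@H]2Oc3c(ccc(OS(C)(=O)=O)c3OS(C)(=O)=O)[C@@H](OC(=O)c4ccc(OCc5ccccc5)c(OCc5ccccc5)c4O[C@H](C=C)c4ccc(OCc5ccccc5)cc4)[C@H]2O[Si](C)(C)C(C)(C)C | intermediate
24 | 1-aryl-1-alkoxyethene from 23 (C=CH2 in place of the ester C=O, stereocentres as in 23) | C(c1ccccc1)Oc1ccc(cc1)[C@H]2Oc3c(ccc(OS(C)(=O)=O)c3OS(C)(=O)=O)[C@@H](OC(=C)c4ccc(OCc5ccccc5)c(OCc5ccccc5)c4O[C@H](C=C)c4ccc(OCc5ccccc5)cc4)[C@H]2O[Si](C)(C)C(C)(C)C | intermediate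
25 | protected unit A (as in 13) carrying on O-4 the (2R)-7,8-bis(benzyloxy)-2-[4-(benzyloxy)phenyl]-2H-chromen-4-yl group | C(c1ccccc1)Oc1ccc(cc1)[C@H]2Oc3c(ccc(OS(C)(=O)=O)c3OS(C)(=O)=O)[C@@H](OC4=C[C@H](c5ccc(OCc6ccccc6)cc5)Oc5c4ccc(OCc6ccccc6)c5OCc6ccccc6)[C@H]2O[Si](C)(C)C(C)(C)C | intermediate
26 | 3,4-epoxide of 25 on the chromene face opposite the C2 aryl of unit B (epoxy ketal) | C(c1ccccc1)Oc1ccc(cc1)[C@H]2Oc3c(ccc(OS(C)(=O)=O)c3OS(C)(=O)=O)[C@@H](O[C@]45O[C@H]4[C@H](c6ccc(OCc7ccccc7)cc6)Oc6c5ccc(OCc7ccccc7)c6OCc7ccccc7)[C@H]2O[Si](C)(C)C(C)(C)C | intermediate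
27 | protected dimer: unit A (2R,3R,4R) with 3-O-TBS, 7,8-di-O-mesyl and 4'-O-benzyl; unit B (2S,3R,4R) with free 3-OH and 7,8,4'-tri-O-benzyl; C4–O–C4 | C(c1ccccc1)Oc1ccc(cc1)[C@H]2Oc3c(ccc(OS(C)(=O)=O)c3OS(C)(=O)=O)[C@@H](O[C@@H]4c5ccc(OCc6ccccc6)c(OCc6ccccc6)c5O[C@@H](c5ccc(OCc6ccccc6)cc5)[C@@H]4O)[C@H]2O[Si](C)(C)C(C)(C)C | intermediate
28 | dimer 27 without the silyl group (both 3-hydroxyls free) | C(c1ccccc1)Oc1ccc(cc1)[C@H]2Oc3c(ccc(OS(C)(=O)=O)c3OS(C)(=O)=O)[C@@H](O[C@@H]4c5ccc(OCc6ccccc6)c(OCc6ccccc6)c5O[C@@H](c5ccc(OCc6ccccc6)cc5)[C@@H]4O)[C@H]2O | intermediate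
29 | dimer 28 without the mesyl groups (7,8-catechol of unit A free, four benzyl ethers left) | C(c1ccccc1)Oc1ccc(cc1)[C@H]2Oc3c(ccc(O)c3O)[C@@H](O[C@@H]4c5ccc(OCc6ccccc6)c(OCc6ccccc6)c5O[C@@H](c5ccc(OCc6ccccc6)cc5)[C@@H]4O)[C@H]2O | intermediate
30 | CNP0241481.1: (2R,3R,4R)-7,8,4'-trihydroxyflavan-3-ol 4-O-[(2S,3R,4R)-3,7,8,4'-tetrahydroxyflavan-4-yl] ether | Oc1ccc([C@H]2Oc3c(ccc(O)c3O)[C@@H](O[C@@H]3c4ccc(O)c(O)c4O[C@@H](c4ccc(O)cc4)[C@@H]3O)[C@H]2O)cc1 | target

**Step count and risks**
Total step count: 20. Longest linear sequence: 14 steps (steps 1 to 8, then 15 to 20).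

Steps most likely to fail:

1. Step 17. What may go wrong: hydride may be delivered to the wrong face of the C4 oxocarbenium ion. Axial delivery cis to O-3 would give the 3,4-trans ether. The epoxy ketal may also collapse by proton loss before it is reduced. Fallback, from 25 back to 27: 25 is epoxidised as before to 26, and the cold solution is treated with MgBr2·OEt2 (CH2Cl2, −78 → −30 °C) with no hydride donor present. The oxocarbenium–alkoxide pair should then collapse by a suprafacial 1,2-shift of the C3 hydrogen to C4 (semipinacol-type rearrangement), which puts the new C4–H on the face opposite the former epoxide oxygen. This gives the (2S,4R)-4-alkoxyflavan-3-one F1. Reduction with NaBH4 and CeCl3·7H2O at −78 °C, by axial delivery anti to the pseudo-axial 4-alkoxy group, then gives 27.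

2. Step 16. What may go wrong: methylenation of the hindered, electron-rich benzoate may be incomplete; aluminium residues may ionise the benzylic ester or the enol ether; ring closure at the 1,1-disubstituted enol ether may be slow; and C2 may erode through reversible electrocyclic opening of the chromene. Fallback, from 23 straight to 25: a reduced titanium ethylidene (TiCl4, Zn, PbCl2 cat., TMEDA, CH3CHBr2, THF, 65 °C) reverses the order of events. The alkylidene first exchanges at the terminal vinyl group and the resulting titanium alkylidene then olefinates the ester carbonyl within the ring, so no acyclic enol ether and no ruthenium carbene are needed. This fallback makes no compound outside the list (F0).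

3. Step 13. What may go wrong: the hindered, hydrogen-bonded salicylate phenoxide may react slowly or give the linear ether, and the product ether may lose enantiomeric purity by re-ionisation. Fallback, from 19 back to 20: commercial 4-(benzyloxy)benzaldehyde (O=Cc1ccc(OCc2ccccc2)cc1) is treated with HC≡CMgBr to give racemic 1-[4-(benzyloxy)phenyl]prop-2-yn-1-ol F2, which is acetylated (Ac2O, pyridine) to 1-[4-(benzyloxy)phenyl]prop-2-yn-1-yl acetate F3. Copper-catalysed enantioconvergent propargylic etherification of 19 with F3 (CuOTf·0.5C6H6, the 2,6-bis(4-phenyl-4,5-dihydrooxazol-2-yl)pyridine enantiomer that gives the (R)-ether, i-Pr2NEt, MeOH, −20 °C; copper allenylidene intermediate) gives benzyl 3,4-bis(benzyloxy)-2-{[(1R)-1-[4-(benzyloxy)phenyl]prop-2-yn-1-yl]oxy}benzoate F4. Semihydrogenation of the terminal alkyne (H2, Pd/CaCO3–Pb(OAc)2, quinoline, EtOAc) then gives 20.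

**Further compounds**
F1 | step 17 | (2S,4R)-7,8-bis(benzyloxy)-2-[4-(benzyloxy)phenyl]-4-{[unit A of 13]oxy}chroman-3-one (2,4-trans) | C(c1ccccc1)Oc1ccc(cc1)[C@H]2Oc3c(ccc(OS(C)(=O)=O)c3OS(C)(=O)=O)[C@@H](O[C@@H]4c5ccc(OCc6ccccc6)c(OCc6ccccc6)c5O[C@@H](c5ccc(OCc6ccccc6)cc5)C4=O)[C@H]2O[Si](C)(C)C(C)(C)C
F0 | step 16 | none | none
F2 | step 13 | 1-[4-(benzyloxy)phenyl]prop-2-yn-1-ol (racemic) | OC(C#C)c1ccc(OCc2ccccc2)cc1
F3 | step 13 | 1-[4-(benzyloxy)phenyl]prop-2-yn-1-yl acetate (racemic) | CC(=O)OC(C#C)c1ccc(OCc2ccccc2)cc1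
F4 | step 13 | benzyl 3,4-bis(benzyloxy)-2-{[(1R)-1-[4-(benzyloxy)phenyl]prop-2-yn-1-yl]oxy}benzoate | O=C(OCc1ccccc1)c1ccc(OCc2ccccc2)c(OCc2ccccc2)c1O[C@H](C#C)c1ccc(OCc2ccccc2)cc1
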